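**Plan**

1. Cuts: both MOM ethers last; C3–H back to C3–CO2allyl (quaternary C3); ring C at C2–C3 and O1–C8a, which releases O1–C2 as formaldehyde; then C3–CO2allyl, C3–C1′ (ring B) and C6–geranyl.
2. Forward order: the ring A ketone is iodinated, protected and geranylated; the ring B bromide is joined at C3 by ketone α-arylation; the allyl ester is placed on C3; ring C is then closed in one operation with formaldehyde.
3. Enabling feature: the C4 carbonyl sits between C3 and ring A carbon C4a, so it makes C3 a carbon nucleophile toward CH2=O (C2) and, being ortho to C8a, turns C8a–F into an SNAr site for the new C2–O1 alkoxide.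
4. The C3 ester helper raises the acidity of C3–H, blocks dehydration and double addition, and leaves in the step that creates the stereocentre.
5. Stereochemistry: C3 is (S) by CIP analysis of the target; it comes from ligand-controlled enantioselective protonation in step 8. The E-alkene is carried in with geranyl bromide.

Key step: step 7

Assumption: in step 8 the (R)-ligand is taken to deliver the (3S) ketone by analogy with related 3-aryl chroman-4-one substrates; the sense would be checked on the first run and the (S)-ligand used instead if it proves opposite.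

Geranyl = (2E)-3,7-dimethylocta-2,6-dien-1-yl throughout.

**Route**

Step 1
Reactants: 1 1-(2-fluoro-4-hydroxyphenyl)ethan-1-one
Product: 2 1-(2-fluoro-4-hydroxy-5-iodophenyl)ethan-1-one
Conditions: NIS (1.05 equiv), p-TsOH·H2O (10 mol%), MeCN, 0 °C → rt
Reagents that add atoms: N-iodosuccinimide, O=C1CCC(=O)N1I
Why: Electrophilic aromatic iodination ortho to the free phenol, where position 5 (para to fluorine, unflanked) should be preferred over position 3 (between OH and F) and the acetyl group disfavours a second iodination.

Step 2
Reactants: 2 1-(2-fluoro-4-hydroxy-5-iodophenyl)ethan-1-one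
Product: 3 1-[2-fluoro-5-iodo-4-(methoxymethoxy)phenyl]ethan-1-one
Conditions: MOMCl, iPr2NEt, CH2Cl2, 0 °C → rt
Reagents that add atoms: chloromethyl methyl ether, COCCl
Why: Williamson-type O-alkylation of the phenol (MOM protection), needed because a free phenoxide para to the carbonyl would quench the organozinc and later switch off the SNAr.

Step 3
Reactants: 3 1-[2-fluoro-5-iodo-4-(methoxymethoxy)phenyl]ethan-1-one; 4 geranyl bromide
Product: 6 1-[5-geranyl-2-fluoro-4-(methoxymethoxy)phenyl]ethan-1-one, via arylzinc iodide 5 (not isolated)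
Conditions: Zn dust, LiCl, THF, 25–50 °C; then Pd(PPh3)4 (3 mol%), geranyl bromide, THF, 0 °C → rt
Reagents that add atoms: none
Why: LiCl-promoted direct zinc insertion into the aryl iodide tolerates the methyl ketone, and the Negishi allyl–aryl coupling runs through a π-geranyl palladium intermediate that is arylated at its unsubstituted terminus, so the linear skeleton and E geometry should be kept (copper catalysis is avoided because it favours SN2′ attack).

Step 4
Reactants: 7 4-bromo-3-methoxyphenol
Product: 8 1-bromo-2-methoxy-4-(methoxymethoxy)benzene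
Conditions: MOMCl, iPr2NEt, CH2Cl2, 0 °C → rt
Reagents that add atoms: chloromethyl methyl ether, COCCl
Why: Williamson-type MOM protection of the phenol, giving a ring B bromide that is inert to base and to the later fluoride release.

Step 5
Reactants: 6 1-[5-geranyl-2-fluoro-4-(methoxymethoxy)phenyl]ethan-1-one; 8 1-bromo-2-methoxy-4-(methoxymethoxy)benzene
Product: 9 1-[5-geranyl-2-fluoro-4-(methoxymethoxy)phenyl]-2-[2-methoxy-4-(methoxymethoxy)phenyl]ethan-1-one
Conditions: Pd2(dba)3 (2 mol%), Xantphos (4.5 mol%), K3PO4, toluene, 80 °C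
Reagents that add atoms: none
Why: Palladium-catalysed α-arylation of a methyl ketone enolate, in which the ortho methoxy group of the aryl palladium species hinders a second arylation, K3PO4 is too weak a nucleophile to displace fluoride, and the trisubstituted alkenes are not Heck-competent.

Step 6
Reactants: 9 1-[5-geranyl-2-fluoro-4-(methoxymethoxy)phenyl]-2-[2-methoxy-4-(methoxymethoxy)phenyl]ethan-1-one
Product: 10 allyl 3-[5-geranyl-2-fluoro-4-(methoxymethoxy)phenyl]-2-[2-methoxy-4-(methoxymethoxy)phenyl]-3-oxopropanoate (racemic)
Conditions: NaH (2.5 equiv), diallyl carbonate (3 equiv), THF, 60 °C; AcOH quench, 0 °C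
Reagents that add atoms: diallyl carbonate, C=CCOC(=O)OCC=C
Why: Claisen-type C-acylation of the ketone enolate with a dialkyl carbonate, driven by formation of the doubly stabilised sodium enolate of 10 (any enol carbonate is returned by allyloxide), while the aryl fluoride stays untouched because every ketone is present as its enolate, as in the carbalkoxylation of 2-halogenated acetophenones.

Step 7
Reactants: 10 allyl 3-[5-geranyl-2-fluoro-4-(methoxymethoxy)phenyl]-2-[2-methoxy-4-(methoxymethoxy)phenyl]-3-oxopropanoate; 11 formaldehyde (as paraformaldehyde)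
Product: 13 allyl 6-geranyl-7-(methoxymethoxy)-3-[2-methoxy-4-(methoxymethoxy)phenyl]-4-oxochromane-3-carboxylate (racemic), via hydroxymethyl adduct 12 (not isolated)
Conditions: (CH2O)n (3 equiv), Cs2CO3 (1.5 equiv), DMF, rt → 50 °C
Reagents that add atoms: none
Why: Proposed new method: Carbonate forms the stabilised enolate of 10, which adds through C3 to formaldehyde (C2–C3 bond) to give alkoxide 12; since C3 is now quaternary the C4 carbonyl can no longer be masked as an enolate and, being ortho to C8a, it activates the C8a–F bond for addition–elimination by the C2–O1 alkoxide through a Meisenheimer intermediate (O1–C8a bond), fluoride loss being irreversible. The closest known reaction types are the base-mediated hydroxymethylation of β-keto esters with formaldehyde and the domino condensation–SNAr ring closures of 2-fluoroaroyl acetates used for 4-quinolones, which have not been joined with formaldehyde as the one-carbon-one-oxygen unit to close a chroman-4-one. Ring C closes as a six-membered ring by intramolecular SNAr, a 6-exo-trig attack of oxygen on the fluorine-bearing arene carbon. The new quaternary centre C3 is formed as a racemate on purpose, no control being needed because step 8 removes the ester and sets C3 afresh. The step needs C-hydroxymethylation followed by ring closure in preference to retro-aldol, dehydration, a second addition or attack of the ester-enolate oxygen on C8a: the absence of a second hydrogen at C3 excludes dehydration and double addition, excess formaldehyde returns any retro-aldol material, and a localised primary alkoxide is a far better SNAr nucleophile than a delocalised enolate oxygen. The C7 OMOM group is meta to C8a and does not donate into the attacked carbon, and MOM instead of silyl protection is used because the step liberates fluoride.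

Step 8
Reactants: 13 allyl 6-geranyl-7-(methoxymethoxy)-3-[2-methoxy-4-(methoxymethoxy)phenyl]-4-oxochromane-3-carboxylate (racemic)
Product: 14 (3S)-6-geranyl-7-(methoxymethoxy)-3-[2-methoxy-4-(methoxymethoxy)phenyl]-2,3-dihydro-4H-chromen-4-one
Conditions: Pd2(dba)3 (5 mol%), (R)-(CF3)3-t-BuPHOX (12.5 mol%), Meldrum's acid (2.5 equiv), THF, 5 °C → rt
Reagents that add atoms: none
Why: Decarboxylative asymmetric protonation, in which zerovalent palladium ionises the allyl ester, CO2 is lost and the PHOX-bound palladium enolate is protonated at C3 on one face by Meldrum's acid (which also takes up the allyl group), a reaction type with direct precedent for 3-aryl chroman-4-ones carrying ortho-substituted aryl groups, so that the ligand is the sole source of the (S) configuration.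

Step 9
Reactants: 14 (3S)-6-geranyl-7-(methoxymethoxy)-3-[2-methoxy-4-(methoxymethoxy)phenyl]-2,3-dihydro-4H-chromen-4-one
Product: 15 (3S)-6-geranyl-7-hydroxy-3-(4-hydroxy-2-methoxyphenyl)-2,3-dihydro-4H-chromen-4-one
Conditions: HCl (1.25 M in MeOH), THF, 0 °C → rt
Reagents that add atoms: none
Why: Acid-catalysed acetal exchange of both aryl MOM ethers with methanol (transacetalisation to dimethoxymethane) under dilute, cold conditions chosen so that neither enolisation at C3 nor protonation of the geranyl alkenes should compete.

**Compound list**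

1 | 1-(2-fluoro-4-hydroxyphenyl)ethan-1-one | CC(=O)c1ccc(O)cc1F | starting material
2 | 1-(2-fluoro-4-hydroxy-5-iodophenyl)ethan-1-one | CC(=O)c1cc(I)c(O)cc1F | intermediate
3 | 1-[2-fluoro-5-iodo-4-(methoxymethoxy)phenyl]ethan-1-one | CC(=O)c1cc(I)c(OCOC)cc1F | intermediate
4 | geranyl bromide, (2E)-1-bromo-3,7-dimethylocta-2,6-diene | BrC/C=C(\C)CCC=C(C)C | starting material
5 | [5-acetyl-4-fluoro-2-(methoxymethoxy)phenyl]zinc iodide (LiCl complex in THF) | CC(=O)c1cc([Zn]I)c(OCOC)cc1F | intermediate
6 | 1-{5-[(2E)-3,7-dimethylocta-2,6-dien-1-yl]-2-fluoro-4-(methoxymethoxy)phenyl}ethan-1-one | CC(=O)c1cc(C/C=C(\C)CCC=C(C)C)c(OCOC)cc1F | intermediate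
7 | 4-bromo-3-methoxyphenol | COc1cc(O)ccc1Br | starting material
8 | 1-bromo-2-methoxy-4-(methoxymethoxy)benzene | COCOc1ccc(Br)c(OC)c1 | intermediate
9 | 1-[5-geranyl-2-fluoro-4-(methoxymethoxy)phenyl]-2-[2-methoxy-4-(methoxymethoxy)phenyl]ethan-1-one | COCOc1ccc(CC(=O)c2cc(C/C=C(\C)CCC=C(C)C)c(OCOC)cc2F)c(OC)c1 | intermediate
10 | allyl 3-[5-geranyl-2-fluoro-4-(methoxymethoxy)phenyl]-2-[2-methoxy-4-(methoxymethoxy)phenyl]-3-oxopropanoate (racemic) | COCOc1ccc(C(C(=O)OCC=C)C(=O)c2cc(C/C=C(\C)CCC=C(C)C)c(OCOC)cc2F)c(OC)c1 | intermediate
11 | formaldehyde (used as paraformaldehyde) | C=O | starting material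
12 | allyl 2-(hydroxymethyl)-3-[5-geranyl-2-fluoro-4-(methoxymethoxy)phenyl]-2-[2-methoxy-4-(methoxymethoxy)phenyl]-3-oxopropanoate (racemic, present as its cesium alkoxide) | COCOc1ccc(C(CO)(C(=O)OCC=C)C(=O)c2cc(C/C=C(\C)CCC=C(C)C)c(OCOC)cc2F)c(OC)c1 | intermediate
13 | allyl 6-geranyl-7-(methoxymethoxy)-3-[2-methoxy-4-(methoxymethoxy)phenyl]-4-oxochromane-3-carboxylate (racemic) | COCOc1ccc(C2(C(=O)OCC=C)COc3cc(OCOC)c(C/C=C(\C)CCC=C(C)C)cc3C2=O)c(OC)c1 | intermediate
14 | (3S)-6-geranyl-7-(methoxymethoxy)-3-[2-methoxy-4-(methoxymethoxy)phenyl]-2,3-dihydro-4H-chromen-4-one | COc1cc(OCOC)ccc1[C@H]1COc2cc(OCOC)c(C/C=C(\C)CCC=C(C)C)cc2C1=O | intermediate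
15 | (3S)-6-[(2E)-3,7-dimethylocta-2,6-dien-1-yl]-7-hydroxy-3-(4-hydroxy-2-methoxyphenyl)-2,3-dihydro-4H-chromen-4-one | COc1cc(O)ccc1[C@H]1COc2cc(O)c(C/C=C(\C)CCC=C(C)C)cc2C1=O | target

**Step count**

Total steps: 9. Longest linear sequence: 8 (steps 1, 2, 3, 5, 6, 7, 8, 9; step 4 is the side branch).

**Steps most likely to fail**

1. Step 7 (the proposed new method). The O-arylation may be slow because the activating C4 carbonyl is itself conjugated to the para OMOM oxygen. Retro-aldol return would then dominate, and prolonged heating would bring retro-Claisen cleavage of the non-enolisable β-keto ester or premature cyclisation through the ester-enolate oxygen.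
Fallback (known chemistry), setting out from 6 and coming back at 14: ring C would be built from a phenol, so that O1 comes from ring A and C2 from a formamide acetal. Fluoride of 6 is displaced by sodium 2-(trimethylsilyl)ethoxide (NaH, 2-(trimethylsilyl)ethanol, THF/DMF, 60 °C) to give 1-{5-geranyl-4-(methoxymethoxy)-2-[2-(trimethylsilyl)ethoxy]phenyl}ethan-1-one F1. α-Arylation with 8 under the conditions of step 5 should give the corresponding deoxybenzoin F2. TBAF (THF, rt) should release the 2′-hydroxy deoxybenzoin F3. Heating with DMF dimethyl acetal (toluene, 90 °C) should close ring C to the isoflavone F4. Transfer hydrogenation with RuCl(p-cymene)[(S,S)-TsDPEN] and HCO2H/Et3N (EtOAc, 40 °C) should reduce the C2–C3 double bond and then the ketone with dynamic kinetic resolution at the enolisable C3, giving the cis-(3S,4S)-isoflavan-4-ol F5. Dess–Martin periodinane/NaHCO3 (CH2Cl2, 0 °C) should restore the C4 ketone without touching C3 and give 14.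

2. Step 8. Enantioface discrimination in the protonation may be poor or of the wrong sense, decarboxylative allylation at C3 may compete, and the product may partly racemise on work-up.
Fallback, setting out from 13 and coming back at 14: non-selective deallylation–decarboxylation (Pd(PPh3)4, morpholine, THF, rt) should give the racemic MOM-protected isoflavanone F6. The same transfer hydrogenation with dynamic kinetic resolution as in the first fallback should convert it into the cis-(3S,4S)-isoflavan-4-ol F5, and Dess–Martin oxidation should then give 14. The stereocentre is thus set by ketone reduction under equilibrating conditions instead of by protonation.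

3. Step 9. Acid may erode the enantiopurity through enolisation at C3, and the geranyl chain may cyclise onto the unmasked 7-OH.
Fallback, setting out from 13 and coming back at 15: the acid-labile groups are exchanged while C3 is still quaternary and cannot racemise. Methanolic HCl on 13 should give the bis-phenol allyl ester F7. TBSCl/imidazole (DMF, rt) should give the bis-TBS ether F8. The decarboxylative protonation of step 8 should give the (3S) bis-TBS isoflavanone F9. HF·pyridine buffered with pyridine (THF, 0 °C) should remove both aryl silyl ethers without base and give 15.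

**Further compounds**

F1 | step 7 | 1-{5-geranyl-4-(methoxymethoxy)-2-[2-(trimethylsilyl)ethoxy]phenyl}ethan-1-one | CC(=O)c1cc(C/C=C(\C)CCC=C(C)C)c(OCOC)cc1OCC[Si](C)(C)C
F2 | step 7 | 1-{5-geranyl-4-(methoxymethoxy)-2-[2-(trimethylsilyl)ethoxy]phenyl}-2-[2-methoxy-4-(methoxymethoxy)phenyl]ethan-1-one | COCOc1ccc(CC(=O)c2cc(C/C=C(\C)CCC=C(C)C)c(OCOC)cc2OCC[Si](C)(C)C)c(OC)c1
F3 | step 7 | 1-[5-geranyl-2-hydroxy-4-(methoxymethoxy)phenyl]-2-[2-methoxy-4-(methoxymethoxy)phenyl]ethan-1-one | COCOc1ccc(CC(=O)c2cc(C/C=C(\C)CCC=C(C)C)c(OCOC)cc2O)c(OC)c1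
F4 | step 7 | 6-geranyl-7-(methoxymethoxy)-3-[2-methoxy-4-(methoxymethoxy)phenyl]-4H-chromen-4-one | COCOc1ccc(-c2coc3cc(OCOC)c(C/C=C(\C)CCC=C(C)C)cc3c2=O)c(OC)c1
F5 | step 7 | (3S,4S)-6-geranyl-7-(methoxymethoxy)-3-[2-methoxy-4-(methoxymethoxy)phenyl]chroman-4-ol (cis) | COc1cc(OCOC)ccc1[C@H]1COc2cc(OCOC)c(C/C=C(\C)CCC=C(C)C)cc2[C@H]1O
F6 | step 8 | racemic 6-geranyl-7-(methoxymethoxy)-3-[2-methoxy-4-(methoxymethoxy)phenyl]-2,3-dihydro-4H-chromen-4-one | COc1cc(OCOC)ccc1C1COc2cc(OCOC)c(C/C=C(\C)CCC=C(C)C)cc2C1=O
F7 | step 9 | allyl 6-geranyl-7-hydroxy-3-(4-hydroxy-2-methoxyphenyl)-4-oxochromane-3-carboxylate (racemic) | COc1cc(O)ccc1C1(C(=O)OCC=C)COc2cc(O)c(C/C=C(\C)CCC=C(C)C)cc2C1=O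
F8 | step 9 | allyl 7-(tert-butyldimethylsilyloxy)-3-[4-(tert-butyldimethylsilyloxy)-2-methoxyphenyl]-6-geranyl-4-oxochromane-3-carboxylate (racemic) | COc1cc(O[Si](C)(C)C(C)(C)C)ccc1C1(C(=O)OCC=C)COc2cc(O[Si](C)(C)C(C)(C)C)c(C/C=C(\C)CCC=C(C)C)cc2C1=O
F9 | step 9 | (3S)-7-(tert-butyldimethylsilyloxy)-3-[4-(tert-butyldimethylsilyloxy)-2-methoxyphenyl]-6-geranyl-2,3-dihydro-4H-chromen-4-one | COc1cc(O[Si](C)(C)C(C)(C)C)ccc1[C@H]1COc2cc(O[Si](C)(C)C(C)(C)C)c(C/C=C(\C)CCC=C(C)C)cc2C1=O
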